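**Strategy.** The plan cuts the cyclopentane at its only CH2–CH2 bond, C4'–C5' (C1' = quaternary carbon bonded to the bicycle, C2' = CMe2, C3' = CHBr). These two ring atoms are the only unsubstituted, unhindered ones, so both can be alkene termini. A chirality-transferring Ireland–Claisen rearrangement first sets the contiguous quaternary carbons C1'/C2' in an acyclic 1,6-dien-3-one that also carries an alkyne on C1'. Ring-closing metathesis then closes the five-membered ring in one operation. The alkyne later becomes C2/C3 of ring A (alkylation of a cyclohexanedione, hydration, aldol condensation onto a ring B enal); dienone epoxidation and trans-diaxial hydrolysis finish.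

Key step: step 8

Remark: primed locants refer to the cyclopentane as defined above; unprimed locants follow the naphthalen-2(1H)-one numbering of the target (C1–C8a).
Assumption: for step 13 an anti-Prelog ketoreductase that accepts the substrate is taken from a commercial screening panel; such enzymes are known to desymmetrise 2,2-disubstituted cyclohexane-1,3-diones.

Step 1
Reactants: 1 (S)-but-3-yn-2-ol
Product: 3 (S)-pent-3-yn-2-ol, via dilithio dianion 2 (not isolated)
Conditions: n-BuLi (2.1 equiv), THF, −78 °C; MeI (1.0 equiv), DMPU, −78 °C to rt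
Reagents that add atoms: iodomethane, CI
Why: SN2 C-methylation of the lithium acetylide within the alkoxide/acetylide dianion; the chiral-pool carbinol centre is not touched.

Step 2
Reactants: 3 (S)-pent-3-yn-2-ol
Product: 5 (2S,3Z)-4-iodopent-3-en-2-ol, via cyclic vinylalanate 4 (not isolated)
Conditions: NaAlH2(OCH2CH2OMe)2 (Red-Al), THF, 0 °C to rt; then I2, −78 °C
Reagents that add atoms: iodine, II
Why: Hydroxyl-directed trans-hydroalumination of the propargylic alcohol places aluminium on the distal carbon in a five-membered chelate, and iodinolysis with retention gives the Z-vinyl iodide with iodine cis to the carbinol carbon.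

Step 3
Reactants: 5 (2S,3Z)-4-iodopent-3-en-2-ol; 6 tert-butyldimethyl(prop-2-yn-1-yloxy)silane
Product: 7 (2S,3Z)-7-[(tert-butyldimethylsilyl)oxy]-4-methylhept-3-en-5-yn-2-ol
Conditions: PdCl2(PPh3)2 (2 mol%), CuI (4 mol%), Et3N, THF, rt
Reagents that add atoms: none
Why: Sonogashira coupling proceeds with retention of alkene geometry, so the alkyne ends up cis to the carbinol carbon.

Step 4
Reactants: 7 (2S,3Z)-7-[(tert-butyldimethylsilyl)oxy]-4-methylhept-3-en-5-yn-2-ol; 8 2-methylpropanoyl chloride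
Product: 9 (2S,3Z)-7-[(tert-butyldimethylsilyl)oxy]-4-methylhept-3-en-5-yn-2-yl 2-methylpropanoate
Conditions: pyridine, DMAP (cat.), CH2Cl2, 0 °C to rt
Reagents that add atoms: none
Why: DMAP-catalysed acylation (esterification) of the secondary allylic alcohol, with the stereocentre unaffected.

Step 5
Reactants: 9 (2S,3Z)-7-[(tert-butyldimethylsilyl)oxy]-4-methylhept-3-en-5-yn-2-yl 2-methylpropanoate
Product: 12 (3R,4E)-3-{3-[(tert-butyldimethylsilyl)oxy]prop-1-yn-1-yl}-2,2,3-trimethylhex-4-enoic acid, via silyl ketene acetal 10 (not isolated), via trimethylsilyl ester 11 (not isolated)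
Conditions: LiN(iPr)2, Me3SiCl, THF, −78 °C, then 60 °C; aq. NH4Cl work-up
Reagents that add atoms: none
Why: Ireland–Claisen rearrangement: the symmetric (geometry-free) isobutyrate silyl ketene acetal rearranges suprafacially through a chair with the carbinol methyl equatorial, so the S carbinol and the Z alkene should transfer chirality to the new quaternary C1' (R) while forming the C1'–C2' bond and an E-propenyl group.

Step 6
Reactants: 12 (3R,4E)-3-{3-[(tert-butyldimethylsilyl)oxy]prop-1-yn-1-yl}-2,2,3-trimethylhex-4-enoic acid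
Product: 14 (3R,4E)-3-{3-[(tert-butyldimethylsilyl)oxy]prop-1-yn-1-yl}-N-methoxy-N,2,2,3-tetramethylhex-4-enamide, via acid chloride 13 (not isolated)
Conditions: 1-chloro-N,N,2-trimethylprop-1-en-1-amine, CH2Cl2, 0 °C; then MeNH(OMe)·HCl, Et3N
Reagents that add atoms: N,O-dimethylhydroxylamine hydrochloride, Cl.CNOC
Why: Amide formation through an acid chloride generated under neutral conditions tolerates the silyl ether and the hindered α-quaternary acid.

Step 7
Reactants: 14 (3R,4E)-3-{3-[(tert-butyldimethylsilyl)oxy]prop-1-yn-1-yl}-N-methoxy-N,2,2,3-tetramethylhex-4-enamide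
Product: 15 (5R,6E)-5-{3-[(tert-butyldimethylsilyl)oxy]prop-1-yn-1-yl}-4,4,5-trimethylocta-1,6-dien-3-one
Conditions: CH2=CHMgBr, THF, −20 to 0 °C; inverse quench into cold aq. HCl
Reagents that add atoms: vinylmagnesium bromide, C=C[Mg]Br
Why: Weinreb ketone synthesis: the chelated tetrahedral adduct stops at mono-addition and releases the vinyl ketone on acidic quench.

Step 8
Reactants: 15 (5R,6E)-5-{3-[(tert-butyldimethylsilyl)oxy]prop-1-yn-1-yl}-4,4,5-trimethylocta-1,6-dien-3-one
Product: 16 (R)-4-{3-[(tert-butyldimethylsilyl)oxy]prop-1-yn-1-yl}-4,5,5-trimethylcyclopent-2-en-1-one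
Conditions: second-generation Hoveyda–Grubbs catalyst RuCl2(H2IMes)(=CH-C6H4-2-OiPr) (5 mol%), toluene (0.01 M), 80 °C
Reagents that add atoms: none
Why: Ring-closing olefin metathesis: the ruthenium carbene joins the vinyl ketone terminus and the propenyl terminus through [2+2]/retro-[2+2] steps via ruthenacyclobutanes, expels propene and forms C4'=C5', which becomes the C4'H2–C5'H2 bond after step 9. The closest known reaction type is the RCM of 1,6-dien-3-ones to 4,4,5,5-tetrasubstituted cyclopentenones used for 1-aryl-1,2,2-trimethylcyclopentane terpenoids. One ring is closed, the five-membered carbocycle, by alkene–alkene metathesis that leaves an endocyclic double bond. No stereocentre is created, and the quaternary stereocentre C1' from step 5 is untouched. The step needs diene metathesis to outrun enyne metathesis and oligomerisation: the alkyne is internal and shielded, and it sits on the same quaternary carbon as the propenyl group, so an enyne closure from that carbene would need a four-membered ring. The two contiguous quaternary carbons pre-organise the diene for closure (gem-dialkyl effect).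

Step 9
Reactants: 16 (R)-4-{3-[(tert-butyldimethylsilyl)oxy]prop-1-yn-1-yl}-4,5,5-trimethylcyclopent-2-en-1-one
Product: 17 (R)-3-{3-[(tert-butyldimethylsilyl)oxy]prop-1-yn-1-yl}-2,2,3-trimethylcyclopentan-1-one
Conditions: [(Ph3P)CuH]6 (0.4 equiv), H2O (2 equiv), toluene, rt
Reagents that add atoms: none
Why: Conjugate (1,4-) reduction of the enone by copper hydride is chemoselective over the internal alkyne and turns C4'=C5' into the CH2–CH2 unit.

Step 10
Reactants: 17 (R)-3-{3-[(tert-butyldimethylsilyl)oxy]prop-1-yn-1-yl}-2,2,3-trimethylcyclopentan-1-one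
Product: 18 (1S,3R)-3-{3-[(tert-butyldimethylsilyl)oxy]prop-1-yn-1-yl}-2,2,3-trimethylcyclopentan-1-ol
Conditions: (R)-2-methyl-CBS-oxazaborolidine (0.2 equiv), catecholborane, toluene, −78 °C
Reagents that add atoms: none
Why: CBS reduction: the oxazaborolidine differentiates the quaternary C2' (large) from C4'H2 (small), so the R catalyst should give the S carbinol with OH cis to the C1' methyl under reagent control.

Step 11
Reactants: 18 (1S,3R)-3-{3-[(tert-butyldimethylsilyl)oxy]prop-1-yn-1-yl}-2,2,3-trimethylcyclopentan-1-ol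
Product: 19 (1R,3R)-1-bromo-3-(3-bromoprop-1-yn-1-yl)-2,2,3-trimethylcyclopentane
Conditions: Ph3PBr2 (3 equiv), CH2Cl2, 0 °C to reflux
Reagents that add atoms: dibromotriphenylphosphorane, BrP(Br)(c1ccccc1)(c1ccccc1)c1ccccc1
Why: Dehydroxy-bromination: SN2 displacement of the secondary oxyphosphonium with inversion should set the R bromide cis to the alkynyl group, and the same reagent converts the primary silyl ether directly into the propargylic bromide.

Step 12
Reactants: 19 (1R,3R)-1-bromo-3-(3-bromoprop-1-yn-1-yl)-2,2,3-trimethylcyclopentane; 20 2-methylcyclohexane-1,3-dione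
Product: 21 2-{3-[(1R,3R)-3-bromo-1,2,2-trimethylcyclopentyl]prop-2-yn-1-yl}-2-methylcyclohexane-1,3-dione
Conditions: KOH (1 equiv), H2O/1,4-dioxane, 60 °C
Reagents that add atoms: none
Why: SN2 C-alkylation of the stabilised 1,3-dione enolate by the reactive propargylic bromide creates the quaternary, still prochiral, carbon, while the hindered secondary bromide does not react.

Step 13
Reactants: 21 2-{3-[(1R,3R)-3-bromo-1,2,2-trimethylcyclopentyl]prop-2-yn-1-yl}-2-methylcyclohexane-1,3-dione
Product: 22 (2R,3R)-2-{3-[(1R,3R)-3-bromo-1,2,2-trimethylcyclopentyl]prop-2-yn-1-yl}-3-hydroxy-2-methylcyclohexan-1-one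
Conditions: ketoreductase (NADPH-dependent alcohol dehydrogenase, anti-Prelog type), NADP+ (cat.), 2-propanol, phosphate buffer pH 7, DMSO (10%), 30 °C
Reagents that add atoms: none
Why: Enzymatic desymmetrising ketone reduction: hydride delivery to one of the two diastereotopic carbonyls from the methyl face should set the quaternary centre (future C8a) and the carbinol (future C8) together, with OH trans to methyl, under catalyst control.

Step 14
Reactants: 22 (2R,3R)-2-{3-[(1R,3R)-3-bromo-1,2,2-trimethylcyclopentyl]prop-2-yn-1-yl}-3-hydroxy-2-methylcyclohexan-1-one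
Product: 23 (2S,3S)-3-bromo-2-{3-[(1R,3R)-3-bromo-1,2,2-trimethylcyclopentyl]prop-2-yn-1-yl}-2-methylcyclohexan-1-one
Conditions: CBr4, PPh3, CH2Cl2 then toluene, 0 to 60 °C
Reagents that add atoms: carbon tetrabromide, BrC(Br)(Br)Br
Why: Appel reaction: bromide displaces the oxyphosphonium group by SN2 with inversion, giving the bromide cis to the methyl group (future 8S), and the quaternary α-carbon rules out β-elimination towards the ketone.

Step 15
Reactants: 23 (2S,3S)-3-bromo-2-{3-[(1R,3R)-3-bromo-1,2,2-trimethylcyclopentyl]prop-2-yn-1-yl}-2-methylcyclohexan-1-one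
Product: 25 (2S,3S)-3-bromo-2-{3-[(1R,3R)-3-bromo-1,2,2-trimethylcyclopentyl]prop-2-yn-1-yl}-2,6-dimethylcyclohexan-1-one (C6 epimers), via lithium enolate 24 (not isolated)
Conditions: LiN(iPr)2, THF, −78 °C; MeI, −78 to −20 °C
Reagents that add atoms: iodomethane, CI
Why: Kinetic enolate formation at the only enolisable α-carbon and SN2 methylation; the new stereocentre is uncontrolled and is erased in step 16.

Step 16
Reactants: 25 (2S,3S)-3-bromo-2-{3-[(1R,3R)-3-bromo-1,2,2-trimethylcyclopentyl]prop-2-yn-1-yl}-2,6-dimethylcyclohexan-1-one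
Product: 27 (5S,6S)-5-bromo-6-{3-[(1R,3R)-3-bromo-1,2,2-trimethylcyclopentyl]prop-2-yn-1-yl}-2,6-dimethylcyclohex-1-en-1-yl trifluoromethanesulfonate, via potassium enolate 26 (not isolated)
Conditions: KN(SiMe3)2, THF, −78 to 0 °C; PhNTf2
Reagents that add atoms: N-phenylbis(trifluoromethanesulfonimide), O=S(=O)(N(c1ccccc1)S(=O)(=O)C(F)(F)F)C(F)(F)F
Why: O-Sulfonylation of the only possible enolate gives the tetrasubstituted enol triflate (future C4a=C5).

Step 17
Reactants: 27 (5S,6S)-5-bromo-6-{3-[(1R,3R)-3-bromo-1,2,2-trimethylcyclopentyl]prop-2-yn-1-yl}-2,6-dimethylcyclohex-1-en-1-yl trifluoromethanesulfonate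
Product: 28 (5S,6S)-5-bromo-6-{3-[(1R,3R)-3-bromo-1,2,2-trimethylcyclopentyl]-2-oxopropyl}-2,6-dimethylcyclohex-1-en-1-yl trifluoromethanesulfonate
Conditions: Ph3PAuNTf2 (5 mol%), H2O (5 equiv), 1,4-dioxane, 60 °C
Reagents that add atoms: water, O
Why: Gold-catalysed alkyne hydration: water should attack the π-activated alkyne at the carbon remote from the shielding quaternary C1', placing the ketone at the future C2.

Step 18
Reactants: 28 (5S,6S)-5-bromo-6-{3-[(1R,3R)-3-bromo-1,2,2-trimethylcyclopentyl]-2-oxopropyl}-2,6-dimethylcyclohex-1-en-1-yl trifluoromethanesulfonate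
Product: 29 (5S,6S)-5-bromo-6-{3-[(1R,3R)-3-bromo-1,2,2-trimethylcyclopentyl]-2-oxopropyl}-2,6-dimethylcyclohex-1-ene-1-carbaldehyde
Conditions: Pd(OAc)2 (5 mol%), dppp, CO (1 atm), Et3SiH, Et3N, DMF, 70 °C
Reagents that add atoms: carbon monoxide, [C-]#[O+]
Why: Palladium-catalysed reductive carbonylation (formylation) of the enol triflate by oxidative addition, CO insertion and hydride transfer from the silane gives the enal (future C4).

Step 19
Reactants: 29 (5S,6S)-5-bromo-6-{3-[(1R,3R)-3-bromo-1,2,2-trimethylcyclopentyl]-2-oxopropyl}-2,6-dimethylcyclohex-1-ene-1-carbaldehyde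
Product: 31 (8S,8aS)-8-bromo-3-[(1R,3R)-3-bromo-1,2,2-trimethylcyclopentyl]-5,8a-dimethyl-6,7,8,8a-tetrahydronaphthalen-2(1H)-one, via aldol adduct 30 (not isolated)
Conditions: p-TsOH·H2O (cat.), toluene, reflux (Dean–Stark)
Reagents that add atoms: none
Why: Intramolecular aldol condensation: only the enol towards C3 can reach the aldehyde through a six-membered transition state, and dehydration is driven by formation of the linearly conjugated dienone.

Step 20
Reactants: 31 (8S,8aS)-8-bromo-3-[(1R,3R)-3-bromo-1,2,2-trimethylcyclopentyl]-5,8a-dimethyl-6,7,8,8a-tetrahydronaphthalen-2(1H)-one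
Product: 32 (4aR,5S,8S,8aS)-8-bromo-3-[(1R,3R)-3-bromo-1,2,2-trimethylcyclopentyl]-4a,5-epoxy-5,8a-dimethyl-4a,5,6,7,8,8a-hexahydronaphthalen-2(1H)-one
Conditions: mCPBA, NaHCO3, CH2Cl2, 0 °C
Reagents that add atoms: 3-chloroperoxybenzoic acid, OOC(=O)c1cccc(Cl)c1
Why: Peracid (Prilezhaev) epoxidation should select the electron-richer tetrasubstituted γ,δ-alkene over the acyl-substituted α,β-alkene and occur anti to the axial 8a-methyl group, setting the 4a oxygen trans to that methyl.

Step 21
Reactants: 32 (4aR,5S,8S,8aS)-8-bromo-3-[(1R,3R)-3-bromo-1,2,2-trimethylcyclopentyl]-4a,5-epoxy-5,8a-dimethyl-4a,5,6,7,8,8a-hexahydronaphthalen-2(1H)-one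
Product: 33 (4aR,5R,8S,8aS)-8-bromo-3-[(1R,3R)-3-bromo-1,2,2-trimethylcyclopentyl]-4a,5-dihydroxy-5,8a-dimethyl-4a,5,6,7,8,8a-hexahydronaphthalen-2(1H)-one
Conditions: HClO4 (aq., cat.), THF/H2O, 0 °C to rt
Reagents that add atoms: water, O
Why: Acid-catalysed epoxide hydrolysis: water should open the protonated epoxide at the tertiary C5 (remote from the enone) with inversion in the trans-diaxial sense (Fürst–Plattner rule), setting 5R and leaving the 4a oxygen in place as the 4aR alcohol.

**Compound list**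

1 | (S)-but-3-yn-2-ol | C[C@H](O)C#C | starting material
2 | dilithio dianion of 1 (not isolated) | C[C@H]([O-])C#[C-].[Li+].[Li+] | intermediate
3 | (S)-pent-3-yn-2-ol | C[C@H](O)C#CC | intermediate
4 | sodium cyclic alkoxy(vinyl)alanate from 3 (not isolated) | C[C@@H]1O[Al-](OCCOC)(OCCOC)C(C)=C1.[Na+] | intermediate
5 | (2S,3Z)-4-iodopent-3-en-2-ol | C[C@H](O)/C=C(I)/C | intermediate
6 | tert-butyldimethyl(prop-2-yn-1-yloxy)silane | C#CCO[Si](C)(C)C(C)(C)C | starting material
7 | (2S,3Z)-7-[(tert-butyldimethylsilyl)oxy]-4-methylhept-3-en-5-yn-2-ol | C[C@H](O)/C=C(C#CCO[Si](C)(C)C(C)(C)C)/C | intermediate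
8 | 2-methylpropanoyl chloride | CC(C)C(Cl)=O | starting material
9 | (2S,3Z)-7-[(tert-butyldimethylsilyl)oxy]-4-methylhept-3-en-5-yn-2-yl 2-methylpropanoate | C[C@H](OC(=O)C(C)C)/C=C(C#CCO[Si](C)(C)C(C)(C)C)/C | intermediate
10 | trimethylsilyl ketene acetal of 9 (not isolated) | C[C@H](OC(O[Si](C)(C)C)=C(C)C)/C=C(C#CCO[Si](C)(C)C(C)(C)C)/C | intermediate
11 | trimethylsilyl ester of 12 (not isolated) | C[Si](C)(C)OC(=O)C(C)(C)[C@@](C)(C#CCO[Si](C)(C)C(C)(C)C)/C=C/C | intermediate
12 | (3R,4E)-3-{3-[(tert-butyldimethylsilyl)oxy]prop-1-yn-1-yl}-2,2,3-trimethylhex-4-enoic acid | OC(=O)C(C)(C)[C@@](C)(C#CCO[Si](C)(C)C(C)(C)C)/C=C/C | intermediate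
13 | acid chloride of 12 (not isolated) | ClC(=O)C(C)(C)[C@@](C)(C#CCO[Si](C)(C)C(C)(C)C)/C=C/C | intermediate
14 | (3R,4E)-3-{3-[(tert-butyldimethylsilyl)oxy]prop-1-yn-1-yl}-N-methoxy-N,2,2,3-tetramethylhex-4-enamide | CON(C)C(=O)C(C)(C)[C@@](C)(C#CCO[Si](C)(C)C(C)(C)C)/C=C/C | intermediate
15 | (5R,6E)-5-{3-[(tert-butyldimethylsilyl)oxy]prop-1-yn-1-yl}-4,4,5-trimethylocta-1,6-dien-3-one | C=CC(=O)C(C)(C)[C@@](C)(C#CCO[Si](C)(C)C(C)(C)C)/C=C/C | intermediate
16 | (R)-4-{3-[(tert-butyldimethylsilyl)oxy]prop-1-yn-1-yl}-4,5,5-trimethylcyclopent-2-en-1-one | CC1(C)C(=O)C=C[C@]1(C)C#CCO[Si](C)(C)C(C)(C)C | intermediate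
17 | (R)-3-{3-[(tert-butyldimethylsilyl)oxy]prop-1-yn-1-yl}-2,2,3-trimethylcyclopentan-1-one | CC1(C)C(=O)CC[C@]1(C)C#CCO[Si](C)(C)C(C)(C)C | intermediate
18 | (1S,3R)-3-{3-[(tert-butyldimethylsilyl)oxy]prop-1-yn-1-yl}-2,2,3-trimethylcyclopentan-1-ol | CC1(C)[C@@H](O)CC[C@]1(C)C#CCO[Si](C)(C)C(C)(C)C | intermediate
19 | (1R,3R)-1-bromo-3-(3-bromoprop-1-yn-1-yl)-2,2,3-trimethylcyclopentane | CC1(C)[C@H](Br)CC[C@]1(C)C#CCBr | intermediate
20 | 2-methylcyclohexane-1,3-dione | CC1C(=O)CCCC1=O | starting material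
21 | 2-{3-[(1R,3R)-3-bromo-1,2,2-trimethylcyclopentyl]prop-2-yn-1-yl}-2-methylcyclohexane-1,3-dione | CC1(C)[C@H](Br)CC[C@]1(C)C#CCC1(C)C(=O)CCCC1=O | intermediate
22 | (2R,3R)-2-{3-[(1R,3R)-3-bromo-1,2,2-trimethylcyclopentyl]prop-2-yn-1-yl}-3-hydroxy-2-methylcyclohexan-1-one | CC1(C)[C@H](Br)CC[C@]1(C)C#CC[C@@]2(C)C(=O)CCC[C@H]2O | intermediate
23 | (2S,3S)-3-bromo-2-{3-[(1R,3R)-3-bromo-1,2,2-trimethylcyclopentyl]prop-2-yn-1-yl}-2-methylcyclohexan-1-one | CC1(C)[C@H](Br)CC[C@]1(C)C#CC[C@@]2(C)C(=O)CCC[C@@H]2Br | intermediate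
24 | lithium enolate of 23 (not isolated) | CC1(C)[C@H](Br)CC[C@]1(C)C#CC[C@@]2(C)C([O-])=CCC[C@@H]2Br.[Li+] | intermediate
25 | (2S,3S)-3-bromo-2-{3-[(1R,3R)-3-bromo-1,2,2-trimethylcyclopentyl]prop-2-yn-1-yl}-2,6-dimethylcyclohexan-1-one (C6 epimers) | CC1(C)[C@H](Br)CC[C@]1(C)C#CC[C@@]2(C)C(=O)C(C)CC[C@@H]2Br | intermediate
26 | potassium enolate of 25 (not isolated) | CC1(C)[C@H](Br)CC[C@]1(C)C#CC[C@@]2(C)C([O-])=C(C)CC[C@@H]2Br.[K+] | intermediate
27 | (5S,6S)-5-bromo-6-{3-[(1R,3R)-3-bromo-1,2,2-trimethylcyclopentyl]prop-2-yn-1-yl}-2,6-dimethylcyclohex-1-en-1-yl trifluoromethanesulfonate | CC1(C)[C@H](Br)CC[C@]1(C)C#CC[C@@]2(C)C(OS(=O)(=O)C(F)(F)F)=C(C)CC[C@@H]2Br | intermediate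
28 | (5S,6S)-5-bromo-6-{3-[(1R,3R)-3-bromo-1,2,2-trimethylcyclopentyl]-2-oxopropyl}-2,6-dimethylcyclohex-1-en-1-yl trifluoromethanesulfonate | CC1(C)[C@H](Br)CC[C@]1(C)CC(=O)C[C@@]2(C)C(OS(=O)(=O)C(F)(F)F)=C(C)CC[C@@H]2Br | intermediate
29 | (5S,6S)-5-bromo-6-{3-[(1R,3R)-3-bromo-1,2,2-trimethylcyclopentyl]-2-oxopropyl}-2,6-dimethylcyclohex-1-ene-1-carbaldehyde | CC1(C)[C@H](Br)CC[C@]1(C)CC(=O)C[C@@]2(C)C(C=O)=C(C)CC[C@@H]2Br | intermediate
30 | β-hydroxy ketone aldol adduct of 29 (not isolated; C3 and C4 unassigned) | CC1(C)[C@H](Br)CC[C@]1(C)C1C(O)C2=C(C)CC[C@H](Br)[C@@]2(C)CC1=O | intermediate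
31 | (8S,8aS)-8-bromo-3-[(1R,3R)-3-bromo-1,2,2-trimethylcyclopentyl]-5,8a-dimethyl-6,7,8,8a-tetrahydronaphthalen-2(1H)-one | CC1(C)[C@H](Br)CC[C@]1(C)C1=CC2=C(C)CC[C@H](Br)[C@@]2(C)CC1=O | intermediate
32 | (4aR,5S,8S,8aS)-8-bromo-3-[(1R,3R)-3-bromo-1,2,2-trimethylcyclopentyl]-4a,5-epoxy-5,8a-dimethyl-4a,5,6,7,8,8a-hexahydronaphthalen-2(1H)-one | CC1(C)[C@H](Br)CC[C@]1(C)C1=C[C@@]23O[C@@]3(C)CC[C@H](Br)[C@@]2(C)CC1=O | intermediate
33 | (4aR,5R,8S,8aS)-8-bromo-3-[(1R,3R)-3-bromo-1,2,2-trimethylcyclopentyl]-4a,5-dihydroxy-5,8a-dimethyl-4a,5,6,7,8,8a-hexahydronaphthalen-2(1H)-one | CC1(C)[C@H](Br)CC[C@]1(C)C1=C[C@]2(O)[C@](C)(O)CC[C@H](Br)[C@@]2(C)CC1=O | target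

**Totals.** Total step count: 21. Longest linear sequence: 21 steps (1 to 33); 6, 8 and 20 enter as commercial building blocks.

**Steps most likely to fail**

Step 14 (bromination of the neopentyl-type cyclohexyl carbinol). The oxyphosphonium intermediate may ionise, with 1,2-shift or elimination, instead of undergoing clean backside displacement, so that configuration or the skeleton is lost. Fallback: activation and C–Br bond formation are separated. Setting out from 22, O-sulfonylation (Tf2O, pyridine, CH2Cl2, −40 °C) should give (1R,2R)-2-{3-[(1R,3R)-3-bromo-1,2,2-trimethylcyclopentyl]prop-2-yn-1-yl}-2-methyl-3-oxocyclohexyl trifluoromethanesulfonate F1. This isolated sulfonate is then displaced by a non-basic bromide salt (Bu4NBr, toluene, rt) in a non-ionising medium, with inversion, which returns to the route at 23.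

Step 13 (enzymatic desymmetrisation). The bulky, lipophilic dione may not be accepted by the enzyme, or the enzyme may select the wrong diastereotopic carbonyl or the wrong face. Fallback: small-molecule catalysis instead of biocatalysis. Setting out from 21, a CBS reduction with (S)-2-methyl-CBS-oxazaborolidine and catecholborane (toluene, −78 °C) should fix the carbinol configuration (large = quaternary carbon, small = CH2), while attack from the less hindered methyl face selects the carbonyl. This returns directly to 22 without any new compound.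

Step 18 (carbonylative formylation). The acylpalladium intermediate may be intercepted by the enol of the side-chain ketone (O-acylation to an enol lactone) before hydride transfer. Fallback: the one-carbon unit is introduced as a nucleophile, so no acylpalladium species arises. Setting out from 28, Stille coupling with (tributylstannyl)methanol (Pd(PPh3)4, LiCl, 1,4-dioxane, 90 °C) should give 1-[(1R,3R)-3-bromo-1,2,2-trimethylcyclopentyl]-3-[(1S,6S)-6-bromo-2-(hydroxymethyl)-1,3-dimethylcyclohex-2-en-1-yl]propan-2-one F2. Allylic oxidation with MnO2 (CH2Cl2, rt) then returns to the route at 29.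

**Further compounds**

F1 | step 14 | (1R,2R)-2-{3-[(1R,3R)-3-bromo-1,2,2-trimethylcyclopentyl]prop-2-yn-1-yl}-2-methyl-3-oxocyclohexyl trifluoromethanesulfonate | CC1(C)[C@H](Br)CC[C@]1(C)C#CC[C@@]2(C)C(=O)CCC[C@H]2OS(=O)(=O)C(F)(F)F
F0 | step 13 | none | none
F2 | step 18 | 1-[(1R,3R)-3-bromo-1,2,2-trimethylcyclopentyl]-3-[(1S,6S)-6-bromo-2-(hydroxymethyl)-1,3-dimethylcyclohex-2-en-1-yl]propan-2-one | CC1(C)[C@H](Br)CC[C@]1(C)CC(=O)C[C@@]2(C)C(CO)=C(C)CC[C@@H]2Br
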